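## Structural features

The target is a germacranolide whose ten-membered carbocycle (C1–C10) is bridged by one oxygen between C1 and C5, so that C1–C5 and this oxygen form a tetrahydropyran inside an 11-oxabicyclo[5.3.1]undecene. C4 of the pyran is the spiro centre of the 4,15-epoxide, and C6/C7 carry a trans-fused α-methylene-γ-butyrolactone (O–C6, C7, C11(=C13), C12). C8 bears a methacrylate, and C9=C10 is a ring-cis olefin conjugated to the C14 aldehyde (E by the sequence rule, C8 cis to C1). Five of the six stereocentres are contiguous (C4, C5, C6, C7, C8: 4R,5R,6S,7R,8R); the sixth, C1 (R), is tied to C5 by the ether bridge, which forces a cis-2,6-disubstituted pyran. The fragile groups are two polymerisable Michael acceptors (methylene lactone, methacrylate), the enal, the acid-labile 2,2-disubstituted epoxide and the allylic C8 ester next to the doubly activated C7–H. The real difficulty is closing the medium ring and the transannular ether, and setting C4, C5 and C8 beside the lactone, without losing those groups. The key step uses the fact that the only branch points of the lactone ring, C6, C7 and C11, are the γ-, β- and α-carbons of a butenolide: the (S)-butenolide supplies C6, and its CH2–O unit becomes C5 together with the oxygen that ends as the pyran oxygen.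

## Logic of the disconnections

29 ⇒ 28 ⇒ 27. The C14–O bonds are removed. The enal is the most electrophilic group and would interfere with every organometallic and π-allyl step, whereas a C14 methyl is inert and needs no protecting group. The demand is a late, site-selective allylic C–H oxidation of one methyl group in the presence of epoxide and acceptors.

27 ⇒ 26. The C1–O bond of the pyran is cut. C1 is allylic to C9=C10, so it can be made electrophilic as a π-allyl terminus while the oxygen stays on C5. The bicycle becomes a single ten-membered ring. The forward step must attack transannularly with net retention at C1 and must ionise C1–O in preference to the allylic C8 ester.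

26 ⇒ 25. The C4–O and C15–O bonds of the epoxide are cut. The free C5 hydroxyl next to C4=C15 allows a hydroxyl-bound, reagent-controlled oxidant. This removes the C4 stereocentre. The demand is face selection on an exocyclic olefin of a ten-membered ring.

25 ⇒ 24 ⇒ 23. The C11=C13 π bond is traded for C11–H and C13–N. The Michael acceptor stays masked through hydride and organometallic steps. The demand is a quaternisation/elimination mild enough for esters, carbonate and the allylic alcohol.

23 ⇒ 22 ⇒ 21 ⇒ 20. The ring bond C4–C5 is cut, after passing through the C5 ketone. The bond joins an sp2 carbon to a carbonyl carbon whose oxygen is the original butenolide oxygen, and it delivers the allylic alcohol that the next two forward steps need. The ring opens to a chain, and C5 is set by hydride instead of by the ring closure. The demands are a high-dilution medium-ring closure and a face-selective 1,2-reduction.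

20 ⇒ 19 ⇒ 18 ⇒ 17 ⇒ 8 + 16. The C8 ester C–O bond and the C8–C9 bond are cut, with adjustment of the C5 oxidation level. This divides the molecule into two pieces of similar size, 8 (C5–C8, C11–C13) and 16 (C9, C10, C14, C1–C4, C15). The forward coupling must use the alkenyl iodide of 16 and leave its bromide, keep the olefin geometry, and set C8.

8 ⇒ 7 ⇒ 2 + 3 + 4. C7–C8 and C11–C13 are cut (key step). Two skeletal bonds and two stereocentres come from one operation on a chiral-pool lactone. The demands are 1,4- over 1,2-addition and the trans,trans arrangement.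

2 ⇒ 1. The O–Si bond is cut; the silyl group is chosen for steric bulk and acid stability.

16 ⇒ 15 ⇒ 14 ⇒ 13. The carbonate C–O bond, the C9–I bond and the C10–C14 bond are cut. One hydroxyl-directed anti-carbometalation fixes the trisubstituted olefin with iodine cis to C1. The demand is regiocontrol (methyl to C10) and tolerance of the 2-bromoalkene.

13 ⇒ 12 ⇒ 11 ⇒ 10 ⇒ 9. C1 is resolved, C1–C10 is cut (acetylide plus aldehyde), and the C4–Br and C15–H bonds are cut (hydrobromination). All materials are simple; the demand is Markovnikov addition to a terminal alkyne and an efficient resolution.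

## Other disconnections considered

Alternative 1: The ten-membered ring is traced back to a cis-fused decalin by re-forming C5–C10. In the forward direction a C5 alkoxide expels a C9 sulfonate (Grob fragmentation) to give the 9-en-5-one A1. In its favour, the ring is made by ring opening, with no dilution and no entropic penalty. The anti-periplanar requirement fixes the ring-cis C9=C10 geometry stereospecifically, and C1, C4, C6, C7 and C8 can be set on a rigid six-membered scaffold. Against it, the fragmentation substrate must carry six oxygenated carbons and the quaternary C10, which means a long linear sequence and four kinds of protecting group. A1 still lacks the lactone, so the isopropenyl methyl must be raised to the acid level and C14 to the aldehyde, two allylic oxidations that compete. The C5 ketone has to be reduced and etherified, the diol turned into the epoxide, and C6 (α to the ketone, bearing a leaving group) is exposed to base. On ring formation and olefin geometry Alternative 1 is the better plan, since the chosen route must close a medium ring and correct C5 afterwards. On C14 the two are equal, as both rely on a late allylic oxidation. On the lactone and on step economy the chosen plan is better, because C6, C7 and the masked methylene are in place after its second step.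

Alternative 2: The lactone is cut at C7–C11 and at the acyl C–O bond. In the forward direction the carbanion of a phosphonoacetate ester on O6 opens a trans C7–C8 epoxide at C7 to give the α-phosphono lactone A2. In its favour, C7 is set by inversion and C8–OH emerges free with defined configuration, which is better than the substrate-dependent C8 addition of the chosen plan. The phosphonate gives the exo-methylene by olefination with formaldehyde, the equal of the amine elimination. The pyran is made early on open-chain material, where cis-2,6 control is routine, which is better than a transannular closure. Against it, 5-exo attack at C7 must beat 6-endo attack at C8, and a stabilised phosphonoacetate anion is a sluggish nucleophile for an unactivated epoxide. The carbocycle must then be closed onto a preformed pyran (C9–C10 aldol condensation), which requires the pyran to place both arms axially in an eight-membered ring closure. The C4=C15 epoxidation would be left without a directing hydroxyl. Step counts should be similar. The chosen plan places its risk in a ten-membered closure followed by a proximity-driven ether formation, Alternative 2 in an eight-membered closure at the end.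

Alternative 3: The pyran C5–O bond and the epoxide C15–O bond are cut. In the forward direction Pd(PPh3)4 (zerovalent palladium) ionises a C5 vinyl epoxide, the C1 hydroxyl closes the pyran at C5, and the released C4 alkoxide displaces chloride from C15 to give the vinyl pyran A3. In its favour, one catalytic step makes both ether rings, and C4 comes from an acyclic epoxide set under reagent control. That is better than the epoxidation inside a ten-membered ring in the chosen plan. The mechanistic type (allylpalladium etherification) is the same one the chosen plan uses, so the two are equal there. Against it, A3 holds only C1–C5, C15 and two short arms. The lactone with C6, C7, C8 and C11–C13, and the carbocycle, would have to be built from a vinyl group next to a spiro-epoxide that must survive all those steps. The chosen plan has C6 and C7 from the chiral pool at its second step. Erosion at C5 by π-allyl isomerisation is a further concern. On structure the two plans are complementary (ether first versus lactone first). On step economy the chosen plan should be shorter, because three contiguous lactone stereocentres are harder to add late than an ether bridge.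

Key step: step 2

Remark on the chemistry: the sequence-rule E enal has C8 cis to C1 across C9=C10, so the olefin is carried from a (Z)-alkenyl iodide and C14 is oxidised last.
Remark on the structures: the (S)-butenolide and the trans,trans adduct were checked against C6 and C7 of the target and need no correction. The silyl group is changed from tert-butyldimethylsilyl to tert-butyldiphenylsilyl (more shielding of one butenolide face, stable to the aqueous acidic dethioacetalisation).

## Route

Step 1
Reactants: 1 (S)-5-(hydroxymethyl)furan-2(5H)-one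
Product: 2 (S)-5-[(tert-butyldiphenylsilyloxy)methyl]furan-2(5H)-one
Conditions: TBDPSCl, imidazole, CH2Cl2, 0 °C → rt
Reagents that add atoms: tert-butyl(chloro)diphenylsilane, CC(C)(C)[Si](Cl)(c1ccccc1)c1ccccc1
Why: Imidazole-assisted silylation of the primary alcohol; C6 is untouched, and the bulky, acid-stable silyl group is chosen for face shielding in step 2 and survival in step 3.

Step 2
Reactants: 2 (S)-5-[(tert-butyldiphenylsilyloxy)methyl]furan-2(5H)-one; 3 1,3-dithiane; 4 dimethylmethyleneiminium iodide
Product: 7 (3R,4S,5S)-5-[(tert-butyldiphenylsilyloxy)methyl]-3-[(dimethylamino)methyl]-4-(1,3-dithian-2-yl)dihydrofuran-2(3H)-one, via 2-lithio-1,3-dithiane 5 (not isolated), via lithium lactone enolate 6 (not isolated)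
Conditions: 3, n-BuLi, THF, −30 °C; HMPA (2 equiv; DMPU as substitute), −78 °C; add 2; then 4, −78 → −20 °C
Reagents that add atoms: n-butyllithium, [Li]CCCC (lithium of intermediates 5 and 6 only)
Why: n-BuLi deprotonates 3 to 5, and HMPA converts its contact ion pair into a solvent-separated one, which diverts the sulfur-stabilised carbanion from the carbonyl to conjugate (Michael) addition at C7 of 2. The lithium enolate 6 is not protonated but alkylated at C11 by the iminium ion 4 (Mannich reaction), so C7–C8 and C11–C13 form in one flask. The closest known reaction type is the tandem conjugate addition–enolate trapping of 5-substituted butenolides by sulfur-stabilised carbanions. No ring is closed; the lactone and dithiane rings are carried through unchanged. C7 is controlled by the C6 silyloxymethyl group, which blocks one face of the flat butenolide so that the nucleophile enters anti to it. C11 is controlled by the new C7 dithianyl group, which sends the iminium ion to the opposite enolate face, giving the trans,trans lactone, also the more stable arrangement. The step needs 1,4- over 1,2-addition and over γ-deprotonation (secured by the polar cosolvent, −78 °C and adding the non-enolisable electrophile only after the addition) and face selectivity at C7 and C11 (secured by the bulky C6 substituent). The aminomethyl group is a latent exo-methylene and the dithiane carbon is C8 at the aldehyde level.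

Step 3
Reactants: 7 trans,trans dithianyl Mannich lactone
Product: 8 (2S,3S,4R)-2-[(tert-butyldiphenylsilyloxy)methyl]-4-[(dimethylamino)methyl]-5-oxotetrahydrofuran-3-carbaldehyde
Conditions: PhI(OCOCF3)2, TFA (1.1 equiv), MeCN–H2O 9:1, 0 °C; aq. NaHCO3
Reagents that add atoms: water, O
Why: Oxidative dethioacetalisation with a hypervalent iodine reagent; the amine is held as its trifluoroacetate so that it is not oxidised, and C7 is already in its more stable trans,trans arrangement.

Step 4
Reactants: 9 pent-4-yn-1-ol
Product: 10 4-bromopent-4-en-1-ol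
Conditions: Et4N+ HBr2−, CH2Cl2, 40 °C
Reagents that add atoms: hydrogen bromide (from tetraethylammonium hydrogen dibromide), Br
Why: Markovnikov hydrobromination of the terminal alkyne gives the 2-bromoalkene (future C4=C15 with the halide on C4) without affecting the alcohol.

Step 5
Reactants: 10 4-bromopent-4-en-1-ol
Product: 11 4-bromopent-4-enal
Conditions: TEMPO (10 mol%), PhI(OAc)2, CH2Cl2, rt
Reagents that add atoms: none
Why: Oxoammonium-mediated oxidation of the primary alcohol stops at the aldehyde; the vinyl bromide is inert.

Step 6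
Reactants: 11 4-bromopent-4-enal
Product: 12 rac-6-bromohept-6-en-1-yn-3-ol
Conditions: ethynylmagnesium bromide, THF, −78 → 0 °C; aq. NH4Cl
Reagents that add atoms: ethynylmagnesium bromide, C#C[Mg]Br
Why: Grignard 1,2-addition of the acetylide forms C1–C10 and the C1 carbinol as a racemate.

Step 7
Reactants: 12 rac-6-bromohept-6-en-1-yn-3-ol
Product: 13 (R)-6-bromohept-6-en-1-yn-3-ol
Conditions: immobilised Candida antarctica lipase B, vinyl acetate, hexane, 30 °C, run slightly beyond half conversion
Reagents that add atoms: none
Why: Lipase-catalysed kinetic resolution by transesterification; with ethynyl as the smaller and the alkyl chain as the larger group the enzyme should acylate the (S)-alcohol, so the required (R)-alcohol remains and is separated from the (S)-acetate.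

Step 8
Reactants: 13 (R)-6-bromohept-6-en-1-yn-3-ol
Product: 15 (3R,1Z)-6-bromo-1-iodo-2-methylhepta-1,6-dien-3-ol, via cyclic alkenylmagnesium alkoxide 14 (not isolated)
Conditions: MeMgBr (3 equiv), CuI (10 mol%), THF, −20 °C → rt; then I2, −40 → 0 °C
Reagents that add atoms: methylmagnesium bromide, C[Mg]Br; iodine, II
Why: Copper-catalysed, hydroxyl-directed anti-carbomagnesiation of the propargylic alkoxide puts methyl (C14) on C10 and magnesium on C9 inside the five-membered chelate 14. Iodinolysis with retention should therefore give the (Z)-iodide with iodine cis to C1; C1 and the 2-bromoalkene are not involved.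

Step 9
Reactants: 15 (3R,1Z)-6-bromo-1-iodo-2-methylhepta-1,6-dien-3-ol
Product: 16 tert-butyl (3R,1Z)-6-bromo-1-iodo-2-methylhepta-1,6-dien-3-yl carbonate
Conditions: Boc2O, DMAP (cat.), MeCN, rt
Reagents that add atoms: di-tert-butyl dicarbonate, CC(C)(C)OC(=O)OC(=O)OC(C)(C)C
Why: DMAP-catalysed acylation of the allylic alcohol with retention at C1; the tert-butyl carbonate is a robust protecting group now and the leaving group of the allylpalladium step later.

Step 10
Reactants: 8 lactone aldehyde; 16 alkenyl iodide carbonate
Product: 17 (3R,4R,5S)-4-[(1R,2Z,4R)-7-bromo-4-(tert-butoxycarbonyloxy)-1-hydroxy-3-methylocta-2,7-dien-1-yl]-5-[(tert-butyldiphenylsilyloxy)methyl]-3-[(dimethylamino)methyl]dihydrofuran-2(3H)-one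
Conditions: CrCl2 (6 equiv), NiCl2 (1 mol%), DMSO, rt, 16 in 1.5-fold excess
Reagents that add atoms: none
Why: Nozaki–Hiyama–Kishi reaction. Zerovalent nickel inserts into the alkenyl iodide much faster than into the 2-bromoalkene, and the alkenylchromium species (trivalent chromium) adds only to the aldehyde with retention of olefin geometry. C8 should form mainly as 8R by polar 1,3-anti induction from the C6–O bond, the two α-branches being ring carbons of similar size; the epimers should be separable.

Step 11
Reactants: 17 C8 allylic alcohol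
Product: 18 C8 methacrylate of 17: (1R,2Z,4R)-7-bromo-4-(tert-butoxycarbonyloxy)-1-{(2S,3R,4R)-2-[(tert-butyldiphenylsilyloxy)methyl]-4-[(dimethylamino)methyl]-5-oxotetrahydrofuran-3-yl}-3-methylocta-2,7-dien-1-yl methacrylate
Conditions: methacrylic anhydride, Et3N, DMAP (cat.), BHT (trace), CH2Cl2, 0 °C → rt
Reagents that add atoms: methacrylic anhydride, CC(=C)C(=O)OC(=O)C(C)=C
Why: DMAP-catalysed esterification with retention at C8; the target's ester is installed now because it also keeps C8–OH from directing or taking part in steps 14 to 19.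

Step 12
Reactants: 18 silyl ether methacrylate
Product: 19 primary C5 alcohol: as 18 with 2-(hydroxymethyl) on the lactone
Conditions: HF·pyridine, THF–pyridine, 0 °C → rt; aq. NaHCO3
Reagents that add atoms: none
Why: Fluoride cleavage of the primary silyl ether under non-basic conditions, so methacrylate, carbonate and lactone survive and no acyl migration is expected.

Step 13
Reactants: 19 primary C5 alcohol
Product: 20 C5 aldehyde: as 18 with 2-formyl on the lactone, (2S,3R,4R)
Conditions: Dess–Martin periodinane, TFA (1 equiv), CH2Cl2, 0 °C → rt; aq. NaHCO3/Na2S2O3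
Reagents that add atoms: none
Why: Dess–Martin oxidation to the α-acyloxy aldehyde without base (amine protonated), so C6 does not epimerise.

Step 14
Reactants: 20 C5 aldehyde with 2-bromoalkene
Product: 21 (1R,5RS,6S,7R,8R,11R,9Z)-1-(tert-butoxycarbonyloxy)-13-(dimethylamino)-5-hydroxy-8-(methacryloyloxy)germacra-4(15),9-dien-12,6-olide (both C5 epimers)
Conditions: CrCl2 (10 equiv), NiCl2 (10 mol%), DMSO, high dilution, slow addition of 20, 25 → 45 °C
Reagents that add atoms: none
Why: Intramolecular Nozaki–Hiyama–Kishi reaction forms C4–C5 and the ten-membered ring; the cis C9=C10 olefin and the trans-lactone bring the termini together, and the slower 2-bromoalkene is met by more NiCl2 and mild warming. C5 forms as a mixture that converges in step 15.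

Step 15
Reactants: 21 macrocyclic C5 alcohols
Product: 22 (1R,6S,7R,8R,11R,9Z)-1-(tert-butoxycarbonyloxy)-13-(dimethylamino)-8-(methacryloyloxy)-5-oxogermacra-4(15),9-dien-12,6-olide
Conditions: Dess–Martin periodinane, TFA (1 equiv), CH2Cl2, 0 °C → rt; aq. NaHCO3/Na2S2O3
Reagents that add atoms: none
Why: Dess–Martin oxidation takes both C5 epimers to one cross-conjugated enone; no base is present, so the C6 hydrogen between ketone and lactone oxygen is not removed.

Step 16
Reactants: 22 macrocyclic enone
Product: 23 (1R,5S,6S,7R,8R,11R,9Z)-1-(tert-butoxycarbonyloxy)-13-(dimethylamino)-5-hydroxy-8-(methacryloyloxy)germacra-4(15),9-dien-12,6-olide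
Conditions: NaBH4, CeCl3·7H2O, MeOH, −78 °C
Reagents that add atoms: none
Why: Luche reduction gives 1,2-reduction of the enone only. Hydride should attack anti to the C6–O bond (Felkin–Anh/Cornforth model for an α-acyloxy ketone), giving the 5,6-syn alcohol (5S here, the spatial arrangement of 5R in the target); the masked acceptor cannot be reduced.

Step 17
Reactants: 23 syn allylic alcohol
Product: 25 (1R,5S,6S,7R,8R,9Z)-1-(tert-butoxycarbonyloxy)-5-hydroxy-8-(methacryloyloxy)germacra-4(15),9,11(13)-trien-12,6-olide, via trimethylammonium iodide 24 (not isolated)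
Conditions: MeI (excess), THF, rt; then satd aq. NaHCO3, EtOAc, rt
Reagents that add atoms: iodomethane, CI (methyl and iodide of intermediate 24 only)
Why: Exhaustive N-methylation followed by bicarbonate-induced E1cB (Hofmann-type) elimination of the β-ammonium lactone unveils C11=C13 after all hydride and organometallic steps; bicarbonate is too weak to epimerise C7.

Step 18
Reactants: 25 allylic alcohol
Product: 26 (1R,4R,5R,6S,7R,8R,9Z)-1-(tert-butoxycarbonyloxy)-4,15-epoxy-5-hydroxy-8-(methacryloyloxy)germacra-9,11(13)-dien-12,6-olide
Conditions: Ti(OiPr)4 (20 mol%), diisopropyl tartrate (24 mol%; enantiomer chosen to give 26), t-BuOOH, 4 Å MS, CH2Cl2, −20 °C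
Reagents that add atoms: tert-butyl hydroperoxide, CC(C)(C)OO
Why: Sharpless asymmetric epoxidation of a secondary 2-substituted allylic alcohol. With the chosen tartrate enantiomer the oxygen goes to the C4=C15 face that gives the (4R)-epoxy alcohol; the other olefins are electron-poor or lack a free allylic hydroxyl.

Step 19
Reactants: 26 epoxy alcohol carbonate
Product: 27 (1R,4R,5R,6S,7R,8R,9Z)-1,5:4,15-diepoxy-8-(methacryloyloxy)germacra-9,11(13)-dien-12,6-olide
Conditions: Pd(PPh3)4 (10 mol%), THF (degassed), rt → 40 °C
Reagents that add atoms: none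
Why: Intramolecular Tsuji–Trost allylic etherification. Zerovalent palladium ionises the C1 carbonate with inversion, the released tert-butoxide deprotonates C5–OH, and the alkoxide attacks C1 anti to palladium, so net retention at C1. The six-membered ether closes across the ring at the terminus remote from the C8 ester, fixing the cis-2,6-pyran and keeping the C9=C10 geometry.

Step 20
Reactants: 27 bicyclic ether with C14 methyl
Product: 28 (1R,4R,5R,6S,7R,8R,9Z)-1,5:4,15-diepoxy-14-hydroxy-8-(methacryloyloxy)germacra-9,11(13)-dien-12,6-olide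
Conditions: SeO2 (0.5 equiv), t-BuOOH, CH2Cl2, rt
Reagents that add atoms: tert-butyl hydroperoxide, CC(C)(C)OO (oxygen relayed by selenium dioxide, O=[Se]=O)
Why: Riley allylic oxidation (ene reaction, then [2,3]-shift) of the only electron-rich olefin. The C14 methyl should react because the other allylic hydrogen on the substituted terminus (C1–H) is at a bridgehead; the reaction type is established for germacranolide methyl groups beside an epoxide and a methylene lactone.

Step 21
Reactants: 28 C14 allylic alcohol
Product: 29 (1R,4R,5R,6S,7R,8R,9E)-1,5:4,15-diepoxy-8-(methacryloyloxy)-14-oxogermacra-9,11(13)-dien-12,6-olide (CNP0257628.1)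
Conditions: MnO2 (excess), CH2Cl2, rt
Reagents that add atoms: none
Why: MnO2 oxidises the primary allylic alcohol to the enal under neutral conditions; epoxide, esters and the ring-cis olefin (E by the sequence rule once C14 is an aldehyde) are unaffected.

## Compound list

1 | (S)-5-(hydroxymethyl)furan-2(5H)-one | OC[C@H]1OC(=O)C=C1 | starting material
2 | (S)-5-[(tert-butyldiphenylsilyloxy)methyl]furan-2(5H)-one | CC(C)(C)[Si](OC[C@H]1OC(=O)C=C1)(c1ccccc1)c1ccccc1 | intermediate
3 | 1,3-dithiane | C1CSCSC1 | starting material
4 | dimethylmethyleneiminium iodide | C=[N+](C)C.[I-] | starting material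
5 | 2-lithio-1,3-dithiane | [Li]C1SCCCS1 | intermediate
6 | lithium enolate of (4S,5S)-5-[(tert-butyldiphenylsilyloxy)methyl]-4-(1,3-dithian-2-yl)dihydrofuran-2(3H)-one | CC(C)(C)[Si](OC[C@H]1OC(O[Li])=C[C@@H]1C1SCCCS1)(c1ccccc1)c1ccccc1 | intermediate
7 | (3R,4S,5S)-5-[(tert-butyldiphenylsilyloxy)methyl]-3-[(dimethylamino)methyl]-4-(1,3-dithian-2-yl)dihydrofuran-2(3H)-one | CC(C)(C)[Si](OC[C@H]1OC(=O)[C@@H](CN(C)C)[C@@H]1C1SCCCS1)(c1ccccc1)c1ccccc1 | intermediate
8 | (2S,3S,4R)-2-[(tert-butyldiphenylsilyloxy)methyl]-4-[(dimethylamino)methyl]-5-oxotetrahydrofuran-3-carbaldehyde | CC(C)(C)[Si](OC[C@H]1OC(=O)[C@@H](CN(C)C)[C@@H]1C=O)(c1ccccc1)c1ccccc1 | intermediate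
9 | pent-4-yn-1-ol | OCCCC#C | starting material
10 | 4-bromopent-4-en-1-ol | OCCCC(Br)=C | intermediate
11 | 4-bromopent-4-enal | O=CCCC(Br)=C | intermediate
12 | rac-6-bromohept-6-en-1-yn-3-ol | C#CC(O)CCC(Br)=C | intermediate
13 | (R)-6-bromohept-6-en-1-yn-3-ol | C#C[C@H](O)CCC(Br)=C | intermediate
14 | (5R)-5-(3-bromobut-3-en-1-yl)-4-methyl-2,5-dihydro-1,2-oxamagnesole (cyclic alkenylmagnesium alkoxide) | CC1=C[Mg]O[C@@H]1CCC(Br)=C | intermediate
15 | (3R,1Z)-6-bromo-1-iodo-2-methylhepta-1,6-dien-3-ol | I/C=C(/C)[C@H](O)CCC(Br)=C | intermediate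
16 | tert-butyl (3R,1Z)-6-bromo-1-iodo-2-methylhepta-1,6-dien-3-yl carbonate | I/C=C(/C)[C@H](OC(=O)OC(C)(C)C)CCC(Br)=C | intermediate
17 | (3R,4R,5S)-4-[(1R,2Z,4R)-7-bromo-4-(tert-butoxycarbonyloxy)-1-hydroxy-3-methylocta-2,7-dien-1-yl]-5-[(tert-butyldiphenylsilyloxy)methyl]-3-[(dimethylamino)methyl]dihydrofuran-2(3H)-one | CC(C)(C)[Si](OC[C@H]1OC(=O)[C@@H](CN(C)C)[C@@H]1[C@H](O)/C=C(/C)[C@H](OC(=O)OC(C)(C)C)CCC(Br)=C)(c1ccccc1)c1ccccc1 | intermediate
18 | (1R,2Z,4R)-7-bromo-4-(tert-butoxycarbonyloxy)-1-{(2S,3R,4R)-2-[(tert-butyldiphenylsilyloxy)methyl]-4-[(dimethylamino)methyl]-5-oxotetrahydrofuran-3-yl}-3-methylocta-2,7-dien-1-yl methacrylate | CC(C)(C)[Si](OC[C@H]1OC(=O)[C@@H](CN(C)C)[C@@H]1[C@H](OC(=O)C(C)=C)/C=C(/C)[C@H](OC(=O)OC(C)(C)C)CCC(Br)=C)(c1ccccc1)c1ccccc1 | intermediate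
19 | (1R,2Z,4R)-7-bromo-4-(tert-butoxycarbonyloxy)-1-{(2S,3R,4R)-4-[(dimethylamino)methyl]-2-(hydroxymethyl)-5-oxotetrahydrofuran-3-yl}-3-methylocta-2,7-dien-1-yl methacrylate | OC[C@H]1OC(=O)[C@@H](CN(C)C)[C@@H]1[C@H](OC(=O)C(C)=C)/C=C(/C)[C@H](OC(=O)OC(C)(C)C)CCC(Br)=C | intermediate
20 | (1R,2Z,4R)-7-bromo-4-(tert-butoxycarbonyloxy)-1-{(2S,3R,4R)-4-[(dimethylamino)methyl]-2-formyl-5-oxotetrahydrofuran-3-yl}-3-methylocta-2,7-dien-1-yl methacrylate | O=C[C@H]1OC(=O)[C@@H](CN(C)C)[C@@H]1[C@H](OC(=O)C(C)=C)/C=C(/C)[C@H](OC(=O)OC(C)(C)C)CCC(Br)=C | intermediate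
21 | (1R,5RS,6S,7R,8R,11R,9Z)-1-(tert-butoxycarbonyloxy)-13-(dimethylamino)-5-hydroxy-8-(methacryloyloxy)germacra-4(15),9-dien-12,6-olide (C5 epimers) | OC1C(=C)CC[C@@H](OC(=O)OC(C)(C)C)/C(C)=C\[C@@H](OC(=O)C(C)=C)[C@H]2[C@H](CN(C)C)C(=O)O[C@H]12 | intermediate
22 | (1R,6S,7R,8R,11R,9Z)-1-(tert-butoxycarbonyloxy)-13-(dimethylamino)-8-(methacryloyloxy)-5-oxogermacra-4(15),9-dien-12,6-olide | O=C1C(=C)CC[C@@H](OC(=O)OC(C)(C)C)/C(C)=C\[C@@H](OC(=O)C(C)=C)[C@H]2[C@H](CN(C)C)C(=O)O[C@H]12 | intermediate
23 | (1R,5S,6S,7R,8R,11R,9Z)-1-(tert-butoxycarbonyloxy)-13-(dimethylamino)-5-hydroxy-8-(methacryloyloxy)germacra-4(15),9-dien-12,6-olide | O[C@H]1C(=C)CC[C@@H](OC(=O)OC(C)(C)C)/C(C)=C\[C@@H](OC(=O)C(C)=C)[C@H]2[C@H](CN(C)C)C(=O)O[C@H]12 | intermediate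
24 | (1R,5S,6S,7R,8R,11R,9Z)-1-(tert-butoxycarbonyloxy)-5-hydroxy-8-(methacryloyloxy)-13-(trimethylammonio)germacra-4(15),9-dien-12,6-olide iodide | O[C@H]1C(=C)CC[C@@H](OC(=O)OC(C)(C)C)/C(C)=C\[C@@H](OC(=O)C(C)=C)[C@H]2[C@H](C[N+](C)(C)C)C(=O)O[C@H]12.[I-] | intermediate
25 | (1R,5S,6S,7R,8R,9Z)-1-(tert-butoxycarbonyloxy)-5-hydroxy-8-(methacryloyloxy)germacra-4(15),9,11(13)-trien-12,6-olide | O[C@H]1C(=C)CC[C@@H](OC(=O)OC(C)(C)C)/C(C)=C\[C@@H](OC(=O)C(C)=C)[C@H]2C(=C)C(=O)O[C@H]12 | intermediate
26 | (1R,4R,5R,6S,7R,8R,9Z)-1-(tert-butoxycarbonyloxy)-4,15-epoxy-5-hydroxy-8-(methacryloyloxy)germacra-9,11(13)-dien-12,6-olide | O[C@H]1[C@]2(CO2)CC[C@@H](OC(=O)OC(C)(C)C)/C(C)=C\[C@@H](OC(=O)C(C)=C)[C@H]2C(=C)C(=O)O[C@H]12 | intermediate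
27 | (1R,4R,5R,6S,7R,8R,9Z)-1,5:4,15-diepoxy-8-(methacryloyloxy)germacra-9,11(13)-dien-12,6-olide | C=C(C)C(=O)O[C@@H]1/C=C(/C)[C@H]2CC[C@@]3(CO3)[C@H](O2)[C@H]2OC(=O)C(=C)[C@@H]21 | intermediate
28 | (1R,4R,5R,6S,7R,8R,9Z)-1,5:4,15-diepoxy-14-hydroxy-8-(methacryloyloxy)germacra-9,11(13)-dien-12,6-olide | C=C(C)C(=O)O[C@@H]1/C=C(/CO)[C@H]2CC[C@@]3(CO3)[C@H](O2)[C@H]2OC(=O)C(=C)[C@@H]21 | intermediate
29 | (1R,4R,5R,6S,7R,8R,9E)-1,5:4,15-diepoxy-8-(methacryloyloxy)-14-oxogermacra-9,11(13)-dien-12,6-olide (CNP0257628.1) | C=C(C)C(=O)O[C@@H]1/C=C(/C=O)[C@H]2CC[C@@]3(CO3)[C@H](O2)[C@H]2OC(=O)C(=C)[C@@H]21 | target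

## Step count and least certain steps

Total step count: 21. Longest linear sequence: 18 steps (9 → 29, steps 4 to 21). The lactone branch from 1 is 15 steps (steps 1 to 3 and 10 to 21).

Step 2 (key step). The hard, basic lithiodithiane may add to the lactone carbonyl or remove the γ-hydrogen of the butenolide (racemisation, ring aromatisation) instead of adding 1,4, and the iminium trapping may be incompletely trans-selective if the enolate equilibrates. Fallback: from 2, the softer tris(phenylthio)methyllithium (from tris(phenylthio)methane and n-BuLi, THF, −78 °C), which adds 1,4 to butenolides without a polar cosolvent, is trapped with 4 to give (3R,4S,5S)-5-[(tert-butyldiphenylsilyloxy)methyl]-3-[(dimethylamino)methyl]-4-[tris(phenylthio)methyl]dihydrofuran-2(3H)-one F1. Hydrolysis (AgNO3, 2,6-lutidine, aq. THF) gives the S-phenyl thioester F2, and Fukuyama reduction (Et3SiH, palladium on carbon, acetone) gives 8, where the route is rejoined.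

Step 19. Zerovalent palladium may also ionise the allylic C8 methacrylate, the π-allyl intermediate may collapse by elimination to a diene, and the transient C5 alkoxide may migrate onto the neighbouring epoxide (Payne rearrangement) before it reaches C1. Fallback: from 25, the etherification is run before the epoxide exists (Pd(PPh3)4, THF) to give (1R,5S,6S,7R,8R,9Z)-1,5-epoxy-8-(methacryloyloxy)germacra-4(15),9,11(13)-trien-12,6-olide F3. Its exocyclic C4=C15 is then epoxidised with dimethyldioxirane (acetone, 0 °C) on the face away from the C6 arm and the eight-membered bridge; the C9=C10 olefin is deactivated by two allylic oxygens. This arrives at 27.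

Step 18. The ten-membered ring may not let the titanium–tartrate-bound C5 alkoxide reach the face of C4=C15 that the tartrate demands, which would mean slow turnover, transesterification by the titanium alkoxide, or loss of facial selectivity. Fallback: a two-step halohydrin route that delivers the oxygen to the face opposite to the one an external electrophile attacks. From 25, NBS in aqueous DME gives (1R,4S,5R,6S,7R,8R,9Z)-15-bromo-1-(tert-butoxycarbonyloxy)-4,5-dihydroxy-8-(methacryloyloxy)germacra-9,11(13)-dien-12,6-olide F4, and DBU (CH2Cl2) closes the epoxide to 26.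

Step 10. Facial selectivity at C8 may be low or reversed, because the aldehyde sits between two ring carbons of similar size and the 1,2- and 1,3-induction models oppose each other. Fallback: from 8 and 16 the (8S)-epimer, (3R,4R,5S)-4-[(1S,2Z,4R)-7-bromo-4-(tert-butoxycarbonyloxy)-1-hydroxy-3-methylocta-2,7-dien-1-yl]-5-[(tert-butyldiphenylsilyloxy)methyl]-3-[(dimethylamino)methyl]dihydrofuran-2(3H)-one F5, is esterified with inversion by Mitsunobu reaction (methacrylic acid, PPh3, DIAD, toluene, 0 °C), which returns to 18.

Step 16. Hydride delivery may follow the ring conformation and not the open-chain model, giving the 5,6-anti alcohol; conjugate reduction of the methylene ketone is a second risk. Fallback: from 22 the 5-epimer, (1R,5R,6S,7R,8R,11R,9Z)-1-(tert-butoxycarbonyloxy)-13-(dimethylamino)-5-hydroxy-8-(methacryloyloxy)germacra-4(15),9-dien-12,6-olide F6, is inverted by Mitsunobu reaction with chloroacetic acid (PPh3, DIAD) to the (5S)-chloroacetate F7. The chloroacetate is removed selectively with thiourea (NaHCO3, EtOH), leaving methacrylate and carbonate, to give 23.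

## Further compounds

F1 | step 2 | (3R,4S,5S)-5-[(tert-butyldiphenylsilyloxy)methyl]-3-[(dimethylamino)methyl]-4-[tris(phenylthio)methyl]dihydrofuran-2(3H)-one | CC(C)(C)[Si](OC[C@H]1OC(=O)[C@@H](CN(C)C)[C@@H]1C(Sc1ccccc1)(Sc1ccccc1)Sc1ccccc1)(c1ccccc1)c1ccccc1
F2 | step 2 | S-phenyl (2S,3S,4R)-2-[(tert-butyldiphenylsilyloxy)methyl]-4-[(dimethylamino)methyl]-5-oxotetrahydrofuran-3-carbothioate | CC(C)(C)[Si](OC[C@H]1OC(=O)[C@@H](CN(C)C)[C@@H]1C(=O)Sc1ccccc1)(c1ccccc1)c1ccccc1
F3 | step 19 | (1R,5S,6S,7R,8R,9Z)-1,5-epoxy-8-(methacryloyloxy)germacra-4(15),9,11(13)-trien-12,6-olide | C=C(C)C(=O)O[C@@H]1/C=C(/C)[C@H]2CCC(=C)[C@H](O2)[C@H]2OC(=O)C(=C)[C@@H]21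
F4 | step 18 | (1R,4S,5R,6S,7R,8R,9Z)-15-bromo-1-(tert-butoxycarbonyloxy)-4,5-dihydroxy-8-(methacryloyloxy)germacra-9,11(13)-dien-12,6-olide | O[C@H]1[C@](O)(CBr)CC[C@@H](OC(=O)OC(C)(C)C)/C(C)=C\[C@@H](OC(=O)C(C)=C)[C@H]2C(=C)C(=O)O[C@H]12
F5 | step 10 | (3R,4R,5S)-4-[(1S,2Z,4R)-7-bromo-4-(tert-butoxycarbonyloxy)-1-hydroxy-3-methylocta-2,7-dien-1-yl]-5-[(tert-butyldiphenylsilyloxy)methyl]-3-[(dimethylamino)methyl]dihydrofuran-2(3H)-one | CC(C)(C)[Si](OC[C@H]1OC(=O)[C@@H](CN(C)C)[C@@H]1[C@@H](O)/C=C(/C)[C@H](OC(=O)OC(C)(C)C)CCC(Br)=C)(c1ccccc1)c1ccccc1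
F6 | step 16 | (1R,5R,6S,7R,8R,11R,9Z)-1-(tert-butoxycarbonyloxy)-13-(dimethylamino)-5-hydroxy-8-(methacryloyloxy)germacra-4(15),9-dien-12,6-olide | O[C@@H]1C(=C)CC[C@@H](OC(=O)OC(C)(C)C)/C(C)=C\[C@@H](OC(=O)C(C)=C)[C@H]2[C@H](CN(C)C)C(=O)O[C@H]12
F7 | step 16 | (1R,5S,6S,7R,8R,11R,9Z)-1-(tert-butoxycarbonyloxy)-5-(chloroacetoxy)-13-(dimethylamino)-8-(methacryloyloxy)germacra-4(15),9-dien-12,6-olide | ClCC(=O)O[C@H]1C(=C)CC[C@@H](OC(=O)OC(C)(C)C)/C(C)=C\[C@@H](OC(=O)C(C)=C)[C@H]2[C@H](CN(C)C)C(=O)O[C@H]12
A1 | alternative 1 | protected germacra-9-en-5-one from the Grob fragmentation (8-O-PMB, 1-O-TES, 6-O-MOM, 4,15-acetonide, 7-isopropenyl) | COc1ccc(cc1)CO[C@@H]2/C=C(/C)[C@H](O[Si](CC)(CC)CC)CC[C@@]3(COC(C)(C)O3)C(=O)[C@@H](OCOC)[C@@H]2C(C)=C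
A2 | alternative 2 | α-(diethoxyphosphoryl) trans-lactone with free C8 hydroxyl, C9 diethyl acetal and preformed 4-methylene pyran | CCOP(=O)(OCC)[C@@H]1C(=O)O[C@H]([C@H]2O[C@@H](CCO[Si](C)(C)C(C)(C)C)CCC2=C)[C@H]1[C@H](O)C(OCC)OCC
A3 | alternative 3 | cis-2,6-disubstituted 5-vinyl tetrahydropyran with 4,15-spiro-epoxide and 2-(tert-butyldimethylsilyloxy)ethyl arm | CC(C)(C)[Si](C)(C)OCC[C@H]1CC[C@@]2(CO2)[C@H](O1)C=C
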